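**Retrosynthetic overview**

1. The target is epioritin-(4β→6)-epioritin-(4β→6)-epioritin-4α-ol. The last disconnections remove nine benzyl ethers and one 3,4-carbonate, then cut the upper C4–C6 bond into the 4β-alkoxyflavan 13 (cation precursor) and the dimer 21.
2. Key disconnection: the middle unit of 21 is cut at C4–C6' while its ring C is contracted, giving the cis-2-aryl-2,3-dihydrobenzofuran-3-carbaldehyde 19 and the bottom unit 15. Forward, acid turns the dihydrofuran ring into ring C by a 1,2-shift of C2, and C6 of 15 traps the C4 cation that results.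
3. Enabling feature: in the middle unit C4 sits on ring A ortho to O1 and para to the 7-oxygen, so a C4 cation is a doubly oxygen-stabilised benzylic cation; C2 carries O1 and a 4-alkoxyphenyl group, so it migrates readily and with retention.
4. All three units come from one flavanone 6 (asymmetric aryl addition to chromone 4). Oxidative ring contraction of 6 leads to 19; reduction, dehydration, hydroboration and oxidation–reduction lead to the epi-flavan-3-ol 12, and from it to the top electrophile 13 and the bottom unit 15.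
5. Order of ring formation: ring A (bought) → pyranone ring of 4 → flavanone 6 → rings C of the bottom and top units (kept from 6) → dihydrofuran ring of 16 (contraction) → ring C of the middle unit (expansion, key step).

Key step: step 15

Assumption: the ligand antipode written in step 3 is taken as the one that gives the 2S flavanone; if the sense of induction is the reverse, its mirror image is used and nothing else changes.
Remark: positions are in flavan numbering (O1, C2, C3, C4, C4a–C8a) unless a benzofuran is named; α/β as in flavonoid usage (the 2-aryl group of every unit is α).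

**Route**

Step 1
Reactants: 1 1-(2,3,4-trihydroxyphenyl)ethan-1-one
Product: 2 1-[3,4-bis(benzyloxy)-2-hydroxyphenyl]ethan-1-one
Conditions: BnBr (2.1 equiv), K2CO3, acetone, reflux
Reagents that add atoms: benzyl bromide BrCc1ccccc1
Why: Williamson ether synthesis; the 2-hydroxyl is held in a hydrogen bond to the acetyl oxygen and is the least nucleophilic, so the 3- and 4-hydroxyls should be benzylated selectively (no stereocenter).

Step 2
Reactants: 2 1-[3,4-bis(benzyloxy)-2-hydroxyphenyl]ethan-1-one
Product: 4 7,8-bis(benzyloxy)-4H-chromen-4-one, via enaminone 3 (not isolated)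
Conditions: Me2NCH(OMe)2, toluene, 100 °C; then conc. HCl, CH2Cl2, 40 °C
Reagents that add atoms: N,N-dimethylformamide dimethyl acetal COC(OC)N(C)C
Why: Enaminone chromone synthesis: condensation of the methyl ketone with the amide acetal, then acid-promoted addition of the phenol to the β-carbon with loss of dimethylamine closes the pyranone ring (no stereocenter).

Step 3
Reactants: 4 7,8-bis(benzyloxy)-4H-chromen-4-one; 5 [4-(benzyloxy)phenyl]boronic acid
Product: 6 (2S)-7,8-bis(benzyloxy)-2-[4-(benzyloxy)phenyl]-2,3-dihydro-4H-chromen-4-one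
Conditions: Pd(OCOCF3)2 (5 mol %), (R)-t-BuPyOx (6 mol %), NH4PF6, H2O, ClCH2CH2Cl, 60 °C
Reagents that add atoms: none
Why: Palladium-catalysed asymmetric conjugate addition of an arylboronic acid to a chromone with a pyridine–oxazoline ligand; C2 is set by the ligand-controlled face of insertion of the C2=C3 bond into the aryl–palladium bond, and water protonates the palladium enolate.

Step 4
Reactants: 6 (2S)-7,8-bis(benzyloxy)-2-[4-(benzyloxy)phenyl]-2,3-dihydro-4H-chromen-4-one
Product: 7 (2S,4S)-7,8-bis(benzyloxy)-2-[4-(benzyloxy)phenyl]chroman-4-ol (2,4-cis)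
Conditions: NaBH4, MeOH–THF, 0 °C
Reagents that add atoms: none
Why: Borohydride reduction of the ketone; hydride should add to give the equatorial 2,4-cis alcohol, a centre that is removed again in step 5.

Step 5
Reactants: 7 (2S,4S)-7,8-bis(benzyloxy)-2-[4-(benzyloxy)phenyl]chroman-4-ol
Product: 8 (2S)-7,8-bis(benzyloxy)-2-[4-(benzyloxy)phenyl]-2H-chromene
Conditions: p-TsOH·H2O (2 mol %), 4 Å molecular sieves, toluene, 60 °C
Reagents that add atoms: none
Why: Acid-catalysed E1 dehydration through the C4 cation (stabilised by O1 and the 7-benzyloxy group) should give the conjugated flav-3-ene; C2 is not touched.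

Step 6
Reactants: 8 (2S)-7,8-bis(benzyloxy)-2-[4-(benzyloxy)phenyl]-2H-chromene
Product: 10 (2R,3S)-7,8-bis(benzyloxy)-2-[4-(benzyloxy)phenyl]chroman-3-ol (2,3-trans), via alkylborane 9 (not isolated)
Conditions: BH3·THF, THF, 0 °C to rt; then NaOH, H2O2, 0 °C
Reagents that add atoms: hydrogen peroxide OO
Why: Hydroboration–oxidation: boron adds to C3 (β to ring A, styrene-type regiochemistry) on the face opposite the C2 aryl group and the C–B bond is oxidised with retention, which sets C3 as 3S (2,3-trans).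

Step 7
Reactants: 10 (2R,3S)-7,8-bis(benzyloxy)-2-[4-(benzyloxy)phenyl]chroman-3-ol
Product: 11 (2R)-7,8-bis(benzyloxy)-2-[4-(benzyloxy)phenyl]chroman-3-one
Conditions: Dess–Martin periodinane, CH2Cl2, rt
Reagents that add atoms: none
Why: Dess–Martin oxidation of the secondary alcohol under non-basic conditions, which should leave the enolisable C2 centre intact, as in the usual inversion of 2,3-trans into 2,3-cis flavan-3-ols.

Step 8
Reactants: 11 (2R)-7,8-bis(benzyloxy)-2-[4-(benzyloxy)phenyl]chroman-3-one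
Product: 12 (2R,3R)-7,8-bis(benzyloxy)-2-[4-(benzyloxy)phenyl]chroman-3-ol (2,3-cis; tri-O-benzyl-epioritin)
Conditions: LiBH(s-Bu)3, THF, −78 °C
Reagents that add atoms: none
Why: Reduction with a bulky trialkylborohydride: equatorial attack gives the axial alcohol cis to the equatorial 2-aryl group, which sets C3 as 3R.

Step 9
Reactants: 12 (2R,3R)-7,8-bis(benzyloxy)-2-[4-(benzyloxy)phenyl]chroman-3-ol
Product: 13 (2R,3R,4S)-7,8-bis(benzyloxy)-2-[4-(benzyloxy)phenyl]-4-(2-ethoxyethoxy)chroman-3-ol (2,3-cis-3,4-trans, 4β ether)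
Conditions: DDQ (2 equiv), EtOCH2CH2OH (5 equiv), CH2Cl2, rt
Reagents that add atoms: 2-ethoxyethanol CCOCCO
Why: Oxidative C4 functionalisation of a flavan-3-ol ether: DDQ abstracts hydride from C4 and the alcohol captures the O1/7-O-stabilised benzylic cation anti to the axial 3-hydroxyl, which sets C4 as the 4β ether.

Step 10
Reactants: 13 (2R,3R,4S)-7,8-bis(benzyloxy)-2-[4-(benzyloxy)phenyl]-4-(2-ethoxyethoxy)chroman-3-ol
Product: 14 tert-butyl (2R,3R,4S)-7,8-bis(benzyloxy)-2-[4-(benzyloxy)phenyl]-4-(2-ethoxyethoxy)chroman-3-yl carbonate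
Conditions: Boc2O, DMAP (cat.), CH2Cl2, rt
Reagents that add atoms: di-tert-butyl dicarbonate CC(C)(C)OC(=O)OC(=O)OC(C)(C)C
Why: DMAP-catalysed acylation of the secondary alcohol; no stereocenter changes.

Step 11
Reactants: 14 tert-butyl (2R,3R,4S)-7,8-bis(benzyloxy)-2-[4-(benzyloxy)phenyl]-4-(2-ethoxyethoxy)chroman-3-yl carbonate
Product: 15 cyclic 3,4-carbonate of (2R,3R,4R)-7,8-bis(benzyloxy)-2-[4-(benzyloxy)phenyl]chromane-3,4-diol (all-cis; tri-O-benzyl-teracacidin carbonate)
Conditions: TMSOTf (10 mol %), CH2Cl2, −78 to −30 °C; Et3N quench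
Reagents that add atoms: none
Why: Lewis-acid ionisation of the axial 4β-alkoxy group regenerates the C4 cation, and the carbonyl oxygen of the neighbouring axial Boc group captures it on the α face (5-exo neighbouring-group participation) with loss of 2-methylpropene, which sets C4 as the 4α oxygen of a cis-fused carbonate.

Step 12
Reactants: 6 (2S)-7,8-bis(benzyloxy)-2-[4-(benzyloxy)phenyl]-2,3-dihydro-4H-chromen-4-one
Product: 16 methyl (2S,3S)-6,7-bis(benzyloxy)-2-[4-(benzyloxy)phenyl]-2,3-dihydro-1-benzofuran-3-carboxylate (trans)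
Conditions: PhI(OAc)2 (1.2 equiv), H2SO4 (cat.), MeOH–HC(OMe)3, 0 °C to rt
Reagents that add atoms: methanol CO
Why: Oxidative ring contraction of a flavanone by a trivalent iodine reagent: the enol ether is iodinated at C3 and ring A (C4a) shifts from C4 to C3 with loss of iodobenzene while C4 becomes the ester carbon; C2 is untouched and the trans ester is expected (C3 is reset in step 13).

Step 13
Reactants: 16 methyl (2S,3S)-6,7-bis(benzyloxy)-2-[4-(benzyloxy)phenyl]-2,3-dihydro-1-benzofuran-3-carboxylate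
Product: 18 methyl (2S,3R)-6,7-bis(benzyloxy)-2-[4-(benzyloxy)phenyl]-2,3-dihydro-1-benzofuran-3-carboxylate (cis), via lithium enolate 17 (not isolated)
Conditions: LiN(i-Pr)2, THF, −78 °C; then AcOH in THF, −78 °C
Reagents that add atoms: none
Why: Kinetic protonation of an ester enolate from the face opposite the C2 aryl group should place the ester cis to the aryl group (3R); the ring C–O bond lies in the nodal plane of the enolate, which retards β-elimination.

Step 14
Reactants: 18 methyl (2S,3R)-6,7-bis(benzyloxy)-2-[4-(benzyloxy)phenyl]-2,3-dihydro-1-benzofuran-3-carboxylate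
Product: 19 (2S,3R)-6,7-bis(benzyloxy)-2-[4-(benzyloxy)phenyl]-2,3-dihydro-1-benzofuran-3-carbaldehyde (cis)
Conditions: i-Bu2AlH (1.05 equiv), CH2Cl2, −78 °C; cold aq. KNaC4H4O6 work-up, used crude at once
Reagents that add atoms: none
Why: Partial reduction of a methyl ester by a dialkylaluminium hydride through the tetrahedral aluminate at low temperature; the neutral cold work-up and immediate use should keep the epimerisable cis centre.

Step 15
Reactants: 19 (2S,3R)-6,7-bis(benzyloxy)-2-[4-(benzyloxy)phenyl]-2,3-dihydro-1-benzofuran-3-carbaldehyde; 15 tri-O-benzyl-teracacidin carbonate (3 equiv, excess recovered)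
Product: 21 hexa-O-benzyl-epioritin-(4β→6)-epioritin-4α-ol 3,4-carbonate (upper unit 2,3-cis-3,4-trans; free 3-OH; its C4 bonded to C6 of the unit from 15), via flavan-4-yl cation 20 (not isolated)
Conditions: Tf2NH (20 mol %), CH2Cl2, −78 to −40 °C, slow addition of 19 to 15 and the acid; Et3N quench
Reagents that add atoms: none
Why: Proposed new method: Protonation of the formyl oxygen of 19 gives a hydroxycarbenium ion in which benzofuran C2 (it carries O1 and the 4-benzyloxyphenyl group and migrates readily) shifts with its bonding pair from benzofuran C3 to the formyl carbon, so that the dihydrofuran ring becomes ring C (flavan C2, C3 = former formyl carbon, C4 = former benzofuran C3) with a cation at C4 (ion pair 20) that is captured by C6 of 15, after which the arenium ion gives its proton to the bis(trifluoromethanesulfonyl)amide counter-ion and the acid is returned. The closest known reaction types are the acid-catalysed aldehyde–ketone rearrangement, the ring-enlarging α-ketol rearrangement and, read backwards, the ring-contracting step of the Meinwald rearrangement of aryl epoxides, joined to the known Friedel–Crafts capture of flavan-4-yl cations by flavan nucleophiles. Ring C is closed by a suprafacial 1,2-carbon shift with ring enlargement from five to six atoms, not by a cyclisation, and the shift should be feasible because a hydroxycarbenium ion is exchanged for a benzylic cation stabilised by O1 (ortho) and the 7-benzyloxy group (para), strain of the dihydrofuran ring is released and the capture by 15 is irreversible. C2 migrates with retention and becomes 2R; C3 (3R) is set in the shift, because in the cis aldehyde the formyl group is pseudo-axial and its protonated oxygen should turn endo, over O1 and ring A, where the O3–H···O1 hydrogen bond known from 2,3-cis-flavan-3-ols develops, so that the cation is born as the half-chair with equatorial aryl and axial hydroxyl; C4 (4β-aryl, 3,4-trans, the centre that is 4S in the target) is set by attack of 15 anti to that axial hydroxyl, the rule for 2,3-cis extender units. The step needs the shift to outrun direct hydroxyalkylation of 15 by the protonated aldehyde (secured by the unimolecular shift, slow addition of 19 and −78 °C), migration of C2 instead of hydride or ring A (secured by the cis geometry, which lines the benzofuran C3–C2 bond up with the formyl π* orbital and leaves the C3–H bond in the plane of ring A without benzylic assistance) and attack at C6 instead of C5 of 15 (C6 is para to O1 and ortho to 7-OBn, C5 is peri to C4). The carbonate of 15 should survive because its C4–O bond is pseudo-equatorial, in the plane of ring A, and any ionisation is reversed by the tethered carbonate oxygen, and the free 3-OH of 21 needs no protection for step 16.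

Step 16
Reactants: 13 (2R,3R,4S)-7,8-bis(benzyloxy)-2-[4-(benzyloxy)phenyl]-4-(2-ethoxyethoxy)chroman-3-ol; 21 hexa-O-benzyl-epioritin-(4β→6)-epioritin-4α-ol 3,4-carbonate (2 equiv, excess recovered)
Product: 22 nona-O-benzyl-epioritin-(4β→6)-epioritin-(4β→6)-epioritin-4α-ol 3,4-carbonate
Conditions: TMSOTf (10 mol %), CH2Cl2, −78 °C, slow addition of 13; Et3N quench
Reagents that add atoms: none
Why: Established TMSOTf-promoted Friedel–Crafts coupling of a 4-alkoxyflavan-3-ol with a flavan nucleophile: the C4 cation from 13 is attacked by C6 of the upper unit of 21 (para to O1, ortho to 7-OBn; C6 of the bottom unit is substituted and both C5 positions are peri-shielded) anti to the axial 3-hydroxyl, which sets the top C4 as 4β (3,4-trans).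

Step 17
Reactants: 22 nona-O-benzyl-epioritin-(4β→6)-epioritin-(4β→6)-epioritin-4α-ol 3,4-carbonate
Product: 23 nona-O-benzyl-epioritin-(4β→6)-epioritin-(4β→6)-epioritin-4α-ol
Conditions: K2CO3 (0.2 equiv), MeOH–THF, rt
Reagents that add atoms: none
Why: Base-catalysed methanolysis (transesterification) of the cyclic carbonate while all phenols are still benzylated; no stereocenter is touched.

Step 18
Reactants: 23 nona-O-benzyl-epioritin-(4β→6)-epioritin-(4β→6)-epioritin-4α-ol
Product: 24 epioritin-(4β→6)-epioritin-(4β→6)-epioritin-4α-ol (CNP0140823.1)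
Conditions: H2 (1 atm), Pd(OH)2/C, THF–MeOH, rt, stopped at complete debenzylation
Reagents that add atoms: none
Why: Hydrogenolysis of the nine aryl benzyl ethers over palladium; these should cleave much faster than the equatorial secondary benzylic C4–OH and the ring C2–O1 bonds.

**Compound list**

1 | 1-(2,3,4-trihydroxyphenyl)ethan-1-one | CC(=O)c1ccc(O)c(O)c1O | starting material
2 | 1-[3,4-bis(benzyloxy)-2-hydroxyphenyl]ethan-1-one | CC(=O)c1ccc(OCc2ccccc2)c(OCc2ccccc2)c1O | intermediate
3 | (E)-1-[3,4-bis(benzyloxy)-2-hydroxyphenyl]-3-(dimethylamino)prop-2-en-1-one | CN(C)/C=C/C(=O)c1ccc(OCc2ccccc2)c(OCc2ccccc2)c1O | intermediate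
4 | 7,8-bis(benzyloxy)-4H-chromen-4-one | O=c1ccoc2c1ccc(OCc1ccccc1)c2OCc1ccccc1 | intermediate
5 | [4-(benzyloxy)phenyl]boronic acid | OB(O)c1ccc(OCc2ccccc2)cc1 | starting material
6 | (2S)-7,8-bis(benzyloxy)-2-[4-(benzyloxy)phenyl]-2,3-dihydro-4H-chromen-4-one | c1ccccc1COc1ccc([C@H]2Oc3c(ccc(OCc4ccccc4)c3OCc3ccccc3)C(=O)C2)cc1 | intermediate
7 | (2S,4S)-7,8-bis(benzyloxy)-2-[4-(benzyloxy)phenyl]chroman-4-ol (2,4-cis) | c1ccccc1COc1ccc([C@H]2Oc3c(ccc(OCc4ccccc4)c3OCc3ccccc3)[C@@H](O)C2)cc1 | intermediate
8 | (2S)-7,8-bis(benzyloxy)-2-[4-(benzyloxy)phenyl]-2H-chromene | c1ccccc1COc1ccc([C@H]2Oc3c(ccc(OCc4ccccc4)c3OCc3ccccc3)C=C2)cc1 | intermediate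
9 | C3 alkylborane from 8 (BH2 at C3, trans to the 2-aryl group) | c1ccccc1COc1ccc([C@H]2Oc3c(ccc(OCc4ccccc4)c3OCc3ccccc3)C[C@@H]2B)cc1 | intermediate
10 | (2R,3S)-7,8-bis(benzyloxy)-2-[4-(benzyloxy)phenyl]chroman-3-ol (2,3-trans) | c1ccccc1COc1ccc([C@H]2Oc3c(ccc(OCc4ccccc4)c3OCc3ccccc3)C[C@@H]2O)cc1 | intermediate
11 | (2R)-7,8-bis(benzyloxy)-2-[4-(benzyloxy)phenyl]chroman-3-one | c1ccccc1COc1ccc([C@H]2Oc3c(ccc(OCc4ccccc4)c3OCc3ccccc3)CC2=O)cc1 | intermediate
12 | (2R,3R)-7,8-bis(benzyloxy)-2-[4-(benzyloxy)phenyl]chroman-3-ol (2,3-cis) | c1ccccc1COc1ccc([C@H]2Oc3c(ccc(OCc4ccccc4)c3OCc3ccccc3)C[C@H]2O)cc1 | intermediate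
13 | (2R,3R,4S)-7,8-bis(benzyloxy)-2-[4-(benzyloxy)phenyl]-4-(2-ethoxyethoxy)chroman-3-ol (4β ether) | c1ccccc1COc1ccc([C@H]2Oc3c(ccc(OCc4ccccc4)c3OCc3ccccc3)[C@H](OCCOCC)[C@H]2O)cc1 | intermediate
14 | tert-butyl (2R,3R,4S)-7,8-bis(benzyloxy)-2-[4-(benzyloxy)phenyl]-4-(2-ethoxyethoxy)chroman-3-yl carbonate | c1ccccc1COc1ccc([C@H]2Oc3c(ccc(OCc4ccccc4)c3OCc3ccccc3)[C@H](OCCOCC)[C@H]2OC(=O)OC(C)(C)C)cc1 | intermediate
15 | cyclic 3,4-carbonate of (2R,3R,4R)-7,8-bis(benzyloxy)-2-[4-(benzyloxy)phenyl]chromane-3,4-diol (all-cis) | c1ccccc1COc1ccc([C@H]2Oc3c(ccc(OCc4ccccc4)c3OCc3ccccc3)[C@H]5OC(=O)O[C@@H]25)cc1 | intermediate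
16 | methyl (2S,3S)-6,7-bis(benzyloxy)-2-[4-(benzyloxy)phenyl]-2,3-dihydro-1-benzofuran-3-carboxylate (trans) | c1ccccc1COc1ccc([C@H]2Oc3c(ccc(OCc4ccccc4)c3OCc3ccccc3)[C@@H]2C(=O)OC)cc1 | intermediate
17 | lithium enolate of 16 (C2 is R) | [Li]OC(OC)=C1c2ccc(OCc3ccccc3)c(OCc3ccccc3)c2O[C@@H]1c1ccc(OCc2ccccc2)cc1 | intermediate
18 | methyl (2S,3R)-6,7-bis(benzyloxy)-2-[4-(benzyloxy)phenyl]-2,3-dihydro-1-benzofuran-3-carboxylate (cis) | c1ccccc1COc1ccc([C@H]2Oc3c(ccc(OCc4ccccc4)c3OCc3ccccc3)[C@H]2C(=O)OC)cc1 | intermediate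
19 | (2S,3R)-6,7-bis(benzyloxy)-2-[4-(benzyloxy)phenyl]-2,3-dihydro-1-benzofuran-3-carbaldehyde (cis) | c1ccccc1COc1ccc([C@H]2Oc3c(ccc(OCc4ccccc4)c3OCc3ccccc3)[C@H]2C=O)cc1 | intermediate
20 | (2R,3R)-7,8-bis(benzyloxy)-2-[4-(benzyloxy)phenyl]-3-hydroxychroman-4-ylium bis(trifluoromethanesulfonyl)amide (ion pair) | c1cc2c(c(OCc3ccccc3)c1OCc1ccccc1)O[C@H](c1ccc(OCc3ccccc3)cc1)[C@H](O)[CH+]2.[N-](S(=O)(=O)C(F)(F)F)S(=O)(=O)C(F)(F)F | intermediate
21 | hexa-O-benzyl-epioritin-(4β→6)-epioritin-4α-ol 3,4-carbonate | c1cc2c(c(OCc3ccccc3)c1OCc1ccccc1)O[C@H](c1ccc(OCc3ccccc3)cc1)[C@H](O)[C@H]2c1cc2c(c(OCc3ccccc3)c1OCc1ccccc1)O[C@H](c1ccc(OCc3ccccc3)cc1)[C@H](OC(=O)O3)[C@@H]23 | intermediate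
22 | nona-O-benzyl-epioritin-(4β→6)-epioritin-(4β→6)-epioritin-4α-ol 3,4-carbonate | c1ccccc1COc1ccc([C@H]2Oc3c(ccc(OCc4ccccc4)c3OCc3ccccc3)[C@H](c3cc4c(c(OCc5ccccc5)c3OCc3ccccc3)O[C@H](c3ccc(OCc5ccccc5)cc3)[C@H](O)[C@H]4c3cc4c(c(OCc5ccccc5)c3OCc3ccccc3)O[C@H](c3ccc(OCc5ccccc5)cc3)[C@H](OC(=O)O5)[C@@H]45)[C@H]2O)cc1 | intermediate
23 | nona-O-benzyl-epioritin-(4β→6)-epioritin-(4β→6)-epioritin-4α-ol | c1ccccc1COc1ccc([C@H]2Oc3c(ccc(OCc4ccccc4)c3OCc3ccccc3)[C@H](c3cc4c(c(OCc5ccccc5)c3OCc3ccccc3)O[C@H](c3ccc(OCc5ccccc5)cc3)[C@H](O)[C@H]4c3cc4c(c(OCc5ccccc5)c3OCc3ccccc3)O[C@H](c3ccc(OCc5ccccc5)cc3)[C@H](O)[C@@H]4O)[C@H]2O)cc1 | intermediate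
24 | epioritin-(4β→6)-epioritin-(4β→6)-epioritin-4α-ol; top and middle units 2R,3R,4S, bottom unit 2R,3R,4R | Oc1ccc([C@H]2Oc3c(ccc(O)c3O)[C@H](c3cc4c(c(O)c3O)O[C@H](c3ccc(O)cc3)[C@H](O)[C@H]4c3cc4c(c(O)c3O)O[C@H](c3ccc(O)cc3)[C@H](O)[C@@H]4O)[C@H]2O)cc1 | target

**Summary**

Total step count: 18. Longest linear sequence: 15 steps (steps 1–11, then 15–18).

Steps most likely to fail:

1. Step 15 (Proposed new method). The protonated aldehyde may be attacked directly by 15 at the formyl carbon before the shift. Hydride instead of C2 may migrate, followed by aromatisation to the benzofuran. The cis aldehyde may epimerise through its enol. The exo rotamer may react and give the 2,3-trans series. The benzylic carbonate of 15 may ionise under the strong acid. Fallback (known chemistry): it sets out from 13 and 15 and returns at 21. The 4β-(2-ethoxyethoxy) group of 13 is ionised with catalytic TMSOTf in CH2Cl2 at −78 °C in the presence of excess 15, the conventional flavan-4-yl cation coupling, which should give 21 directly (no new compound, F0).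

2. Step 11. The C4 cation may be captured by ring A of a second molecule (self-condensation) or the Boc group may be lost to acid before the ring closes. Fallback: it sets out from 13 and returns at 15. Acid-catalysed exchange of the 4-alkoxy group for water (p-TsOH, THF–H2O) should give (2R,3R,4S)-7,8-bis(benzyloxy)-2-[4-(benzyloxy)phenyl]chromane-3,4-diol F1. Selective oxidation of its benzylic 4-hydroxyl with MnO2 in CH2Cl2 should give (2R,3S)-7,8-bis(benzyloxy)-2-[4-(benzyloxy)phenyl]-3-hydroxychroman-4-one F2, which is reduced at once with NaBH4 at −40 °C from the β face (anti to the axial 3-hydroxyl and the 2-aryl group) to (2R,3R,4R)-7,8-bis(benzyloxy)-2-[4-(benzyloxy)phenyl]chromane-3,4-diol F3. 1,1'-Carbonyldiimidazole in CH2Cl2 then closes the cis diol to 15.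

3. Step 14. Over-reduction to the alcohol and loss of the cis configuration by enolisation during work-up and handling. Fallback: it sets out from 18 and returns at 19. Exhaustive reduction with LiAlH4 in THF at −78 to 0 °C should give the configurationally stable [(2S,3S)-6,7-bis(benzyloxy)-2-[4-(benzyloxy)phenyl]-2,3-dihydro-1-benzofuran-3-yl]methanol F4. Dess–Martin oxidation buffered with NaHCO3 at 0 °C then releases 19 under non-basic conditions just before step 15.

Further compounds
F0 | step 15 | none | none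
F1 | step 11 | (2R,3R,4S)-7,8-bis(benzyloxy)-2-[4-(benzyloxy)phenyl]chromane-3,4-diol (2,3-cis-3,4-trans) | c1ccccc1COc1ccc([C@H]2Oc3c(ccc(OCc4ccccc4)c3OCc3ccccc3)[C@H](O)[C@H]2O)cc1
F2 | step 11 | (2R,3S)-7,8-bis(benzyloxy)-2-[4-(benzyloxy)phenyl]-3-hydroxychroman-4-one (2,3-cis) | c1ccccc1COc1ccc([C@H]2Oc3c(ccc(OCc4ccccc4)c3OCc3ccccc3)C(=O)[C@H]2O)cc1
F3 | step 11 | (2R,3R,4R)-7,8-bis(benzyloxy)-2-[4-(benzyloxy)phenyl]chromane-3,4-diol (all-cis) | c1ccccc1COc1ccc([C@H]2Oc3c(ccc(OCc4ccccc4)c3OCc3ccccc3)[C@@H](O)[C@H]2O)cc1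
F4 | step 14 | [(2S,3S)-6,7-bis(benzyloxy)-2-[4-(benzyloxy)phenyl]-2,3-dihydro-1-benzofuran-3-yl]methanol (cis) | c1ccccc1COc1ccc([C@H]2Oc3c(ccc(OCc4ccccc4)c3OCc3ccccc3)[C@H]2CO)cc1
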